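## Retrosynthetic overview

1. Azulene numbering is used: C3 i-Pr, C3a OH, C6 Me, C6=C7, C8 O-acyl, C8a Me. Ring A is the cyclopentane and ring B the cycloheptene. The target comes from the C3a,C8-diol by selective acylation of the secondary allylic OH.
2. Key disconnection C3a–C4. Ring B opens to a 2,2,5-trisubstituted cyclopentanone whose quaternary carbon carries a silyl-protected (Z)-3-methylpenta-2,4-dienyl carbinol. In the forward direction a nickel-catalysed reductive ketone–diene cyclisation (7-endo homoallylation) closes ring B.
3. Enabling feature: the ring-fusion carbinol C3a is bis-homoallylic to the ring B olefin, C3a(OH)–C4H2–C5H2–C6(Me)=C7H. This array is the retron of a carbonyl/1,3-diene homoallylation. The diene hangs on the neighbouring quaternary C8a, so C4 can only be delivered cis.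
4. C7–C8 bond: Nozaki–Hiyama–Kishi coupling of (Z)-1-iodo-2-methylbuta-1,3-diene with a non-enolisable β-keto aldehyde.
5. Ring A with C8a: C–C cleavage and ring contraction (1,2-acyl shift) of the catalytically made, enantioenriched epoxide of cheap piperitone. Rings are formed in the order A (step 2), then B (step 9).

Key step: step 9

Assumption: the quinine-derived amine salt is taken to give the (1S,6S)-epoxide. If the sense of induction is the opposite, the quinidine-derived pseudoenantiomer is used in the same way.

## Route

Step 1
Reactants: 1 piperitone (3-methyl-6-(propan-2-yl)cyclohex-2-en-1-one, commercial, any enantiomeric composition)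
Product: 2 (1S,6S)-6-methyl-3-(propan-2-yl)-7-oxabicyclo[4.1.0]heptan-2-one (piperitone oxide, both C3 epimers)
Conditions: 9-amino-9-deoxy-epi-quinine (10 mol %), CF3CO2H (20 mol %), 50 % aq H2O2, 1,4-dioxane, 35 °C
Reagents that add atoms: hydrogen peroxide, OO
Why: Amine-salt (iminium) catalysed asymmetric Weitz–Scheffer epoxidation of a cyclic enone, in which hydroperoxide adds to the β-carbon of the chiral iminium ion on the face left open by the cinchona amine and ring closure fixes both oxirane carbons as (1S,6S), while the labile isopropyl-bearing C3 is deliberately left uncontrolled until step 8.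

Step 2
Reactants: 2 piperitone oxide
Product: 3 (1R)-1-methyl-2-oxo-3-(propan-2-yl)cyclopentane-1-carbaldehyde (both C3 epimers)
Conditions: BF3·OEt2 (0.6 equiv), toluene, 0 → 23 °C; water wash only (no base)
Reagents that add atoms: none
Why: Lewis-acid rearrangement of an α,β-epoxy ketone with 1,2-acyl shift (Meinwald-type ring contraction, the reaction type that turns isophorone oxide into 2-formyl-2,4,4-trimethylcyclopentanone): the tertiary C–O bond ionises, the bond between the carbonyl carbon and the oxirane CH is cleaved as the acyl carbon migrates to the rear of the methyl-bearing carbon, and the oxirane configuration is transferred with inversion into the quaternary centre (future C8a).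

Step 3
Reactants: 4 prop-2-yn-1-ol
Product: 6 (Z)-3-iodo-2-methylprop-2-en-1-ol, via alkenylmagnesium alkoxide 5 (not isolated)
Conditions: MeMgBr (2.5 equiv), CuI (10 mol %), Et2O, −10 → 23 °C; then I2, −20 °C; aq NH4Cl
Reagents that add atoms: methylmagnesium bromide, C[Mg]Br; iodine, II
Why: Copper-catalysed anti-carbomagnesiation of a propargylic alkoxide gives the chelated (Z)-alkenylmagnesium species, and iodinolysis with retention fixes the olefin geometry that later becomes the ring B olefin.

Step 4
Reactants: 6 (Z)-3-iodo-2-methylprop-2-en-1-ol
Product: 7 (Z)-3-iodo-2-methylprop-2-enal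
Conditions: activated MnO2, CH2Cl2, 0 °C, dark
Reagents that add atoms: none
Why: Neutral MnO2 oxidation of an allylic alcohol, kept cold and dark so that the Z-iodoenal does not isomerise.

Step 5
Reactants: 7 (Z)-3-iodo-2-methylprop-2-enal
Product: 8 (Z)-1-iodo-2-methylbuta-1,3-diene (kept as a solution in pentane/Et2O)
Conditions: Ph3PCH3Br, KOt-Bu, Et2O, 0 °C; then 7, −78 → 0 °C
Reagents that add atoms: methyltriphenylphosphonium bromide, C[P+](c1ccccc1)(c1ccccc1)c1ccccc1.[Br-]
Why: Wittig methylenation of the aldehyde, which leaves the trisubstituted Z-iodoalkene untouched because it offers no hydrogen for elimination.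

Step 6
Reactants: 3 keto aldehyde; 8 (Z)-1-iodo-2-methylbuta-1,3-diene
Product: 9 (2R)-2-[(1S,2Z)-1-hydroxy-3-methylpenta-2,4-dien-1-yl]-2-methyl-5-(propan-2-yl)cyclopentan-1-one (both C5 epimers)
Conditions: CrCl2 (4 equiv), NiCl2 (1 mol %), DMSO, 23 °C; water
Reagents that add atoms: none
Why: Nozaki–Hiyama–Kishi coupling, in which the alkenylchromium reagent forms with retention of olefin geometry, adds only to the aldehyde and not to the hindered ketone, and in the donor solvent (no chelation) attacks the Felkin–Anh, dipole-minimised conformer past the methyl group, which should set the carbinol centre (future C8) as (S).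

Step 7
Reactants: 9 dienol ketone
Product: 10 (2R)-2-methyl-2-[(1S,2Z)-3-methyl-1-(triethylsilyloxy)penta-2,4-dien-1-yl]-5-(propan-2-yl)cyclopentan-1-one (both C5 epimers)
Conditions: Et3SiOTf, 2,6-lutidine, CH2Cl2, −78 → 0 °C
Reagents that add atoms: triethylsilyl trifluoromethanesulfonate, CC[Si](CC)(CC)OS(=O)(=O)C(F)(F)F
Why: Silylation of a hindered secondary alcohol with a silyl triflate; the ether blocks retro-aldol cleavage and metal alkoxide formation in steps 8 and 9.

Step 8
Reactants: 10 silyl ether (C5 epimers)
Product: 11 (2R,5R)-2-methyl-2-[(1S,2Z)-3-methyl-1-(triethylsilyloxy)penta-2,4-dien-1-yl]-5-(propan-2-yl)cyclopentan-1-one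
Conditions: NaOMe (0.2 equiv), MeOH–THF, 23 °C; chromatography, minor epimer resubmitted
Reagents that add atoms: none
Why: Base-mediated epimerisation through the only possible enolate (thermodynamic control): in the cyclopentanone half-chair the isopropyl group and the much larger silyloxy-dienyl substituent can both be pseudo-equatorial only when they are trans, so the (5R) epimer (future C3) should predominate.

Step 9
Reactants: 11 (2R,5R)-dienyl ketone
Product: 13 (3R,3aS,8S,8aR)-6,8a-dimethyl-3-(propan-2-yl)-2,3,4,5,8,8a-hexahydroazulene-3a,8(1H)-diol, via bicyclic silyl ether 12 (not isolated)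
Conditions: Ni(acac)2 (10 mol %), Et2Zn (3 equiv), THF (0.01 M, slow addition of 11), 23 → 40 °C; sat. aq NH4Cl; crude 12 in AcOH–THF–H2O (3:1:1), 23 °C
Reagents that add atoms: none
Why: Proposed new method: zerovalent nickel, made in the flask from Ni(acac)2 and Et2Zn, binds the diene and the zinc-activated ketone and couples the diene terminus (future C4) oxidatively to the carbonyl carbon (future C3a), which gives a five-membered oxanickelacycle that is at the same time an η3-allyl complex over C5–C6–C7; ethyl transfer from zinc to nickel, β-hydride elimination (ethene) and C5–H reductive elimination release the ethylzinc alkoxide and regenerate zerovalent nickel. The closest known reaction type is the nickel-catalysed, Et2Zn- or Et3B-promoted homoallylation of aldehydes and ketones by 1,3-dienes, which is established between two molecules (ketones included) and within ω-dienyl aldehydes in the exo mode for five- and six-membered rings; the endo mode, the seven-membered ring and the hindered ketone are new. Ring B closes in a 7-endo mode in which all four diene carbons become ring members, which is possible only because the C6=C7 bond is Z and holds C8 and C5 on the same side. The single new stereocentre C3a is controlled by the quaternary C8a: the short link C8a–C8–C7 lets C4 reach only the ketone face on which the side chain stands, which is also the face anti to the C3 isopropyl group, so the cis-fused ring with OH cis to the angular methyl group should form. Two regioselectivities are needed: C–C bond formation at the diene terminus instead of C5, secured by the allyl stabilisation of the resulting nickel species, and hydrogen delivery to C5 instead of C7, secured by the O–Ni chelate that keeps nickel at C5 as in the known homoallylation, so that the olefin stays at C6=C7. The silyl ether prevents retro-aldol cleavage and ionisation at C8, high dilution disfavours diene oligomerisation, and the mild acid treatment of crude 12 removes the silyl group without touching the allylic or the tertiary alcohol.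

Step 10
Reactants: 13 diol; 14 4-methoxybenzoyl chloride
Product: 15 (3R,3aS,8S,8aR)-3a-hydroxy-6,8a-dimethyl-3-(propan-2-yl)-1,2,3,3a,4,5,8,8a-octahydroazulen-8-yl 4-methoxybenzoate (target)
Conditions: Et3N, DMAP (0.2 equiv), CH2Cl2, 0 → 23 °C
Reagents that add atoms: none
Why: DMAP-catalysed acylation, selective for the secondary allylic alcohol because the tertiary ring-fusion alcohol is too hindered to react; no stereocentre is touched.

## Compound list

1 | piperitone | CC1=CC(=O)C(C(C)C)CC1 | starting material
2 | (1S,6S)-piperitone oxide, C3 epimers | CC(C)C1CC[C@]2(C)O[C@@H]2C1=O | intermediate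
3 | (1R)-1-methyl-2-oxo-3-(propan-2-yl)cyclopentane-1-carbaldehyde, C3 epimers | O=C[C@@]1(C)CCC(C(C)C)C1=O | intermediate
4 | prop-2-yn-1-ol | C#CCO | starting material
5 | bromomagnesium (Z)-3-(bromomagnesio)-2-methylprop-2-en-1-olate | Br[Mg]/C=C(C)\CO[Mg]Br | intermediate
6 | (Z)-3-iodo-2-methylprop-2-en-1-ol | I/C=C(C)\CO | intermediate
7 | (Z)-3-iodo-2-methylprop-2-enal | I/C=C(C)\C=O | intermediate
8 | (Z)-1-iodo-2-methylbuta-1,3-diene | I/C=C(C)\C=C | intermediate
9 | (2R)-2-[(1S,2Z)-1-hydroxy-3-methylpenta-2,4-dien-1-yl]-2-methyl-5-(propan-2-yl)cyclopentan-1-one, C5 epimers | O[C@@H](/C=C(C)\C=C)[C@@]1(C)CCC(C(C)C)C1=O | intermediate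
10 | triethylsilyl ether of 9, C5 epimers | CC[Si](CC)(CC)O[C@@H](/C=C(C)\C=C)[C@@]1(C)CCC(C(C)C)C1=O | intermediate
11 | (2R,5R)-triethylsilyl ether | CC[Si](CC)(CC)O[C@@H](/C=C(C)\C=C)[C@@]1(C)CC[C@H](C(C)C)C1=O | intermediate
12 | (3R,3aS,8S,8aR)-6,8a-dimethyl-3-(propan-2-yl)-8-(triethylsilyloxy)-2,3,4,5,8,8a-hexahydroazulen-3a(1H)-ol | CC[Si](CC)(CC)O[C@H]1C=C(C)CC[C@]2(O)[C@@H](C(C)C)CC[C@]12C | intermediate
13 | (3R,3aS,8S,8aR)-6,8a-dimethyl-3-(propan-2-yl)-2,3,4,5,8,8a-hexahydroazulene-3a,8(1H)-diol | O[C@H]1C=C(C)CC[C@]2(O)[C@@H](C(C)C)CC[C@]12C | intermediate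
14 | 4-methoxybenzoyl chloride | COc1ccc(C(=O)Cl)cc1 | starting material
15 | target ester | COc1ccc(C(=O)O[C@H]2C=C(C)CC[C@]3(O)[C@@H](C(C)C)CC[C@]23C)cc1 | target

## Step count

- Total step count: 10.
- Longest linear sequence: 8 steps (steps 3–10, from prop-2-yn-1-ol). The sequence from piperitone is 7 steps.

## Steps most likely to fail

**Step 9 (Proposed new method).**
- Risk: oxidative coupling at the doubly flanked ketone may be too slow. Nickel hydride-mediated Z-to-E isomerisation or oligomerisation of the diene could then take over, as could hydrogen delivery to the wrong allyl terminus or β-elimination of the silyloxy group.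
- Fallback (known chemistry), from 11 back to 12: the monosubstituted vinyl group is hydroborated chemoselectively with 9-BBN and oxidised with NaBO3 to the primary alcohol F1. Appel iodination (I2, PPh3, imidazole) gives the primary iodide F2. An intramolecular samarium Barbier reaction (SmI2, HMPA, THF) adds the alkylsamarium to the ketone from the same, tether-dictated face and gives 12, where the route is rejoined.

**Step 1.**
- Risk: iminium formation next to the branched α′-carbon may be slow. A mismatched pairing of the catalyst with one substrate enantiomer may also erode conversion or enantiopurity.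
- Fallback (chiral-pool and substrate control instead of catalyst control), from 1 back to 2: 1 is used as its enantioenriched (R)-(−) form. Luche reduction (NaBH4, CeCl3·7H2O, MeOH) by axial hydride attack gives trans-piperitol F3. Hydroxyl-directed epoxidation (VO(acac)2, t-BuOOH) places the oxirane syn to OH and anti to isopropyl and gives the epoxy alcohol F4. Dess–Martin oxidation returns to 2 as its single (3R) epimer.

**Step 6.**
- Risk: facial selectivity at the α-quaternary aldehyde may be poor, or the keto aldehyde may lose its formyl group.
- Fallback (C8 set by reduction on the rigid bicycle instead of by addition), from 9 back to 13: the carbinol epimers of 9 are carried together through steps 7–9. The resulting mixture of 13 and the C8-epimeric diol F5 is oxidised at the allylic carbinol with MnO2 to the single β-hydroxy enone F6. Narasaka–Prasad reduction (Et2BOMe, NaBH4, THF–MeOH, −78 °C) uses the boron chelate to the C3a hydroxyl, which shields one face, and should give the cis-1,3-diol 13.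

## Further compounds

F1 | step 9 | (2R,5R)-2-[(1S,2Z)-5-hydroxy-3-methyl-1-(triethylsilyloxy)pent-2-en-1-yl]-2-methyl-5-(propan-2-yl)cyclopentan-1-one | CC[Si](CC)(CC)O[C@@H](/C=C(C)\CCO)[C@@]1(C)CC[C@H](C(C)C)C1=O
F2 | step 9 | (2R,5R)-2-[(1S,2Z)-5-iodo-3-methyl-1-(triethylsilyloxy)pent-2-en-1-yl]-2-methyl-5-(propan-2-yl)cyclopentan-1-one | CC[Si](CC)(CC)O[C@@H](/C=C(C)\CCI)[C@@]1(C)CC[C@H](C(C)C)C1=O
F3 | step 1 | (1R,6R)-3-methyl-6-(propan-2-yl)cyclohex-2-en-1-ol (trans-piperitol) | CC1=C[C@H](O)[C@@H](C(C)C)CC1
F4 | step 1 | trans-piperitol epoxide (oxirane syn to OH, anti to isopropyl) | CC(C)[C@H]1CC[C@]2(C)O[C@@H]2[C@@H]1O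
F5 | step 6 | (3R,3aS,8R,8aR)-6,8a-dimethyl-3-(propan-2-yl)-2,3,4,5,8,8a-hexahydroazulene-3a,8(1H)-diol | O[C@@H]1C=C(C)CC[C@]2(O)[C@@H](C(C)C)CC[C@]12C
F6 | step 6 | (3R,3aS,8aS)-3a-hydroxy-6,8a-dimethyl-3-(propan-2-yl)-2,3,3a,4,5,8a-hexahydroazulen-8(1H)-one | O=C1C=C(C)CC[C@]2(O)[C@@H](C(C)C)CC[C@]12C
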